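Ring B is never coupled to ring A as an arene; it is grown as a carbocycle on the ring A phenol oxygen and aromatised afterwards. Its ether carbon C1' lies between C2' (OH) and C6' (CH2OH) with the C4' methyl opposite, which is the substitution pattern of a 2-aryloxy-5-methylcyclohexane-1,3-dione with two equivalent carbonyl carbons. A Dieckmann condensation of the ring A ether of methyl 6-hydroxy-3-methyl-5-oxohexanoate, carrying the ring A carboxyl as a tert-butyl ester and the (R)-diol as an acetonide, forms the C1'–C6' bond and closes ring B in one operation. Enol triflation, methoxycarbonylation and dehydrogenation then deliver the aromatic ring.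

Key step: step 10

Assumption: 4-hydroxy-2-methoxybenzaldehyde is taken as purchasable, and the (R)-configured phosphoric acid is assumed to deliver the allyl group to the Re face of the aldehyde as it does with other aryl aldehydes; the enantiomeric acid would be used if the sense proved opposite.

Step 1
Reactants: 1 4-hydroxy-2-methoxybenzaldehyde
Product: 2 2-methoxy-4-{[2-(trimethylsilyl)ethoxy]methoxy}benzaldehyde
Conditions: SEMCl, iPr2NEt, CH2Cl2, 0 °C → rt
Reagents that add atoms: 2-(trimethylsilyl)ethoxymethyl chloride (SEMCl), C[Si](C)(C)CCOCCl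
Why: Williamson-type O-alkylation of the single phenol by the reactive α-chloro ether; the SEM acetal is chosen because its oxygen atoms later direct ortho-lithiation and fluoride removes it without acid.

Step 2
Reactants: 2 2-methoxy-4-{[2-(trimethylsilyl)ethoxy]methoxy}benzaldehyde; 3 2-methylallylboronic acid pinacol ester
Product: 5 (1R)-1-(2-methoxy-4-{[2-(trimethylsilyl)ethoxy]methoxy}phenyl)-3-methylbut-3-en-1-ol, via boronate ester 4 (not isolated)
Conditions: (R)-TRIP phosphoric acid [(R)-3,3'-bis(2,4,6-triisopropylphenyl)-1,1'-binaphthyl-2,2'-diyl hydrogen phosphate] (5 mol%), 4 Å molecular sieves, toluene, −30 °C; then aq. NaHCO3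
Reagents that add atoms: none
Why: Chiral phosphoric acid-catalysed allylboration through a closed chair transition state in which the acid hydrogen-bonds to a boronate oxygen and to the formyl hydrogen; the (R)-configured catalyst should expose the Re face and so set the (R)-carbinol centre, which stays masked as its borate until work-up.

Step 3
Reactants: 5 (1R)-1-(2-methoxy-4-{[2-(trimethylsilyl)ethoxy]methoxy}phenyl)-3-methylbut-3-en-1-ol
Product: 6 (1R)-1-(2-methoxy-4-{[2-(trimethylsilyl)ethoxy]methoxy}phenyl)-3-methylbutane-1,3-diol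
Conditions: Co(acac)2 (cobalt bis(acetylacetonate), 20 mol%), PhSiH3, O2 (1 atm), THF, rt; then aq. Na2S2O3
Reagents that add atoms: dioxygen, O=O
Why: Mukaiyama hydration, in which hydrogen-atom transfer from a cobalt hydride to the 1,1-disubstituted alkene gives the tertiary radical that is trapped by O2 and reduced by the silane to the Markovnikov tertiary alcohol, without touching the carbinol stereocentre.

Step 4
Reactants: 6 (1R)-1-(2-methoxy-4-{[2-(trimethylsilyl)ethoxy]methoxy}phenyl)-3-methylbutane-1,3-diol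
Product: 7 (4R)-4-(2-methoxy-4-{[2-(trimethylsilyl)ethoxy]methoxy}phenyl)-2,2,6,6-tetramethyl-1,3-dioxane
Conditions: 2-methoxypropene, PPTS (2 mol%), CH2Cl2, 0 °C; Et3N quench
Reagents that add atoms: 2-methoxypropene, COC(C)=C
Why: Acid-catalysed acetal exchange with an enol ether closes the 1,3-dioxane under buffered, nearly neutral conditions, so the electron-rich benzylic C–O bond should not ionise and the (R) centre is kept.

Step 5
Reactants: 7 (4R)-4-(2-methoxy-4-{[2-(trimethylsilyl)ethoxy]methoxy}phenyl)-2,2,6,6-tetramethyl-1,3-dioxane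
Product: 9 tert-butyl 2-methoxy-3-[(4R)-2,2,6,6-tetramethyl-1,3-dioxan-4-yl]-6-{[2-(trimethylsilyl)ethoxy]methoxy}benzoate, via aryllithium 8 (not isolated)
Conditions: s-BuLi, TMEDA, THF, −78 °C; then Boc2O, −78 °C → rt; aq. NH4Cl
Reagents that add atoms: di-tert-butyl dicarbonate (Boc2O), CC(C)(C)OC(=O)OC(=O)OC(C)(C)C
Why: Directed ortho-metalation at the only ring position flanked by two coordinating oxygen groups (OMe and the SEM acetal), followed by acylation of the aryllithium with Boc2O, gives the tert-butyl ester directly, and the two ortho substituents stop a second addition.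

Step 6
Reactants: 9 tert-butyl 2-methoxy-3-[(4R)-2,2,6,6-tetramethyl-1,3-dioxan-4-yl]-6-{[2-(trimethylsilyl)ethoxy]methoxy}benzoate
Product: 10 tert-butyl 6-hydroxy-2-methoxy-3-[(4R)-2,2,6,6-tetramethyl-1,3-dioxan-4-yl]benzoate
Conditions: Bu4NF, THF/DMPU, 60 °C; aq. NH4Cl
Reagents that add atoms: none
Why: Fluoride attacks silicon and the SEM group fragments to ethene, formaldehyde and the phenoxide, a non-acidic deprotection that leaves the acetonide and the hindered tert-butyl ester untouched.

Step 7
Reactants: 11 3-methylglutaric anhydride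
Product: 12 5-methoxy-3-methyl-5-oxopentanoic acid (racemic)
Conditions: MeOH, reflux
Reagents that add atoms: methanol, CO
Why: Alcoholysis of a cyclic anhydride; the anhydride is prochiral, so attack at either carbonyl gives the racemic half ester.

Step 8
Reactants: 12 5-methoxy-3-methyl-5-oxopentanoic acid
Product: 15 methyl 6-chloro-3-methyl-5-oxohexanoate (racemic), via acid chloride 13 (not isolated), via diazoketone 14 (not isolated)
Conditions: (COCl)2, DMF (cat.), CH2Cl2, 0 °C → rt, evaporate; Me3SiCHN2, THF/MeCN, 0 °C → rt; then HCl (4 M in dioxane), 0 °C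
Reagents that add atoms: (trimethylsilyl)diazomethane, C[Si](C)(C)C=[N+]=[N-]; hydrogen chloride, Cl
Why: Acid chloride formation, C-acylation of the diazoalkane with loss of Me3SiCl (Arndt–Eistert-type diazoketone synthesis) and protonation of the diazoketone with displacement of N2 by chloride give the chloromethyl ketone while the methyl ester stays intact.

Step 9
Reactants: 10 tert-butyl 6-hydroxy-2-methoxy-3-[(4R)-2,2,6,6-tetramethyl-1,3-dioxan-4-yl]benzoate; 15 methyl 6-chloro-3-methyl-5-oxohexanoate
Product: 16 tert-butyl 2-methoxy-6-[(6-methoxy-4-methyl-2,6-dioxohexyl)oxy]-3-[(4R)-2,2,6,6-tetramethyl-1,3-dioxan-4-yl]benzoate (both epimers at the methyl-bearing chain carbon)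
Conditions: K2CO3, NaI (10 mol%), acetone, 50 °C
Reagents that add atoms: none
Why: Williamson ether synthesis with Finkelstein activation (iodomethyl ketone formed in situ); K2CO3 deprotonates the hydrogen-bonded salicylate phenol but is too weak to start a Claisen condensation.

Step 10
Reactants: 16 tert-butyl 2-methoxy-6-[(6-methoxy-4-methyl-2,6-dioxohexyl)oxy]-3-[(4R)-2,2,6,6-tetramethyl-1,3-dioxan-4-yl]benzoate
Product: 17 tert-butyl 2-methoxy-6-[(4-methyl-2,6-dioxocyclohexyl)oxy]-3-[(4R)-2,2,6,6-tetramethyl-1,3-dioxan-4-yl]benzoate (epimer mixture, largely enolised)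
Conditions: KOtBu (2.5 equiv), THF (0.02 M), 0 °C → rt; then cold 0.5 M HCl to pH 4
Reagents that add atoms: none
Why: KOtBu equilibrates the ketone enolates of 16, the α-aryloxy enolate at C1' adds to the chain methyl ester carbonyl (the future C6'), the tetrahedral intermediate expels methoxide, and the 2-aryloxy-1,3-dione is at once deprotonated to its delocalised enolate, which pulls the equilibrium to the ring-closed side. The closest known reaction type is the Dieckmann (intramolecular Claisen) cyclisation of 5-oxohexanoates to cyclohexane-1,3-diones. Ring B closes in the 6-(enolendo)-exo-trig mode, which is a favoured closure for enolates. No stereocentre has to be controlled: C4' is carried as both epimers, C1' is trigonal in the enol form, and both disappear on aromatisation. The selectivity needed is closure on the chain ester and not on the ring A carboxyl (five-membered benzofuran-3-one); the tert-butyl group and the two ortho substituents (OMe and the ether oxygen) shield that carbonyl, while the enolate on the other side of the ketone could only form a four-membered ring and returns by proton exchange. High dilution keeps intermolecular Claisen and aldol condensation down.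

Step 11
Reactants: 17 tert-butyl 2-methoxy-6-[(4-methyl-2,6-dioxocyclohexyl)oxy]-3-[(4R)-2,2,6,6-tetramethyl-1,3-dioxan-4-yl]benzoate
Product: 18 tert-butyl 2-methoxy-6-({4-methyl-6-oxo-2-[(trifluoromethanesulfonyl)oxy]cyclohex-1-en-1-yl}oxy)-3-[(4R)-2,2,6,6-tetramethyl-1,3-dioxan-4-yl]benzoate (epimer mixture)
Conditions: Tf2O, pyridine, CH2Cl2, −78 → 0 °C
Reagents that add atoms: trifluoromethanesulfonic anhydride (Tf2O), O=S(=O)(OS(=O)(=O)C(F)(F)F)C(F)(F)F
Why: O-Sulfonylation of the enol of the 1,3-dione (a vinylogous acid); the two carbonyl groups are related by the mirror plane through C1' and C4', so either one gives the same vinylogous acyl triflate.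

Step 12
Reactants: 18 tert-butyl 2-methoxy-6-({4-methyl-6-oxo-2-[(trifluoromethanesulfonyl)oxy]cyclohex-1-en-1-yl}oxy)-3-[(4R)-2,2,6,6-tetramethyl-1,3-dioxan-4-yl]benzoate
Product: 19 tert-butyl 2-methoxy-6-{[2-(methoxycarbonyl)-4-methyl-6-oxocyclohex-1-en-1-yl]oxy}-3-[(4R)-2,2,6,6-tetramethyl-1,3-dioxan-4-yl]benzoate (epimer mixture)
Conditions: Pd(OAc)2 (5 mol%), dppp (6 mol%), CO (1 atm), MeOH, Et3N, DMF, 60 °C
Reagents that add atoms: carbon monoxide, [C-]#[O+]; methanol, CO
Why: Palladium-catalysed alkoxycarbonylation of an enol triflate, in which oxidative addition to zerovalent palladium generated from Pd(OAc)2 and the diphosphine, CO insertion and methanolysis of the acyl palladium complex install the carboxyl carbon on C6'.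

Step 13
Reactants: 19 tert-butyl 2-methoxy-6-{[2-(methoxycarbonyl)-4-methyl-6-oxocyclohex-1-en-1-yl]oxy}-3-[(4R)-2,2,6,6-tetramethyl-1,3-dioxan-4-yl]benzoate
Product: 22 tert-butyl 6-[2-hydroxy-6-(methoxycarbonyl)-4-methylphenoxy]-2-methoxy-3-[(4R)-2,2,6,6-tetramethyl-1,3-dioxan-4-yl]benzoate, via sulfilimine adduct 20 (not isolated), via cyclohexadienone 21 (not isolated)
Conditions: LiN(iPr)2, THF, −78 °C; PhS(Cl)=NtBu, −78 °C → rt; aq. NH4Cl
Reagents that add atoms: none
Why: Mukaiyama dehydrogenation, in which the kinetic lithium enolate at C3' attacks sulfur of the sulfinimidoyl chloride, the resulting sulfilimine undergoes syn-elimination below room temperature, and the cross-conjugated dienone tautomerises to the phenol, which removes the C4' stereocentre.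

Step 14
Reactants: 22 tert-butyl 6-[2-hydroxy-6-(methoxycarbonyl)-4-methylphenoxy]-2-methoxy-3-[(4R)-2,2,6,6-tetramethyl-1,3-dioxan-4-yl]benzoate
Product: 23 tert-butyl 6-[2-hydroxy-6-(hydroxymethyl)-4-methylphenoxy]-2-methoxy-3-[(4R)-2,2,6,6-tetramethyl-1,3-dioxan-4-yl]benzoate
Conditions: LiBH4, MeOH (4 equiv), THF, 0 → 40 °C; aq. NH4Cl
Reagents that add atoms: none
Why: Chemoselective hydride reduction in which methanol-activated LiBH4 reduces the unhindered methyl ester (the ring B phenoxide is meta to it), whereas the tert-butyl ester flanked by two ortho substituents is not attacked.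

Step 15
Reactants: 23 tert-butyl 6-[2-hydroxy-6-(hydroxymethyl)-4-methylphenoxy]-2-methoxy-3-[(4R)-2,2,6,6-tetramethyl-1,3-dioxan-4-yl]benzoate
Product: 24 3-[(1R)-1,3-dihydroxy-3-methylbutyl]-6-[2-hydroxy-6-(hydroxymethyl)-4-methylphenoxy]-2-methoxybenzoic acid (CNP0452050.1)
Conditions: TFA/CH2Cl2/H2O (25:70:5), anisole, 0 °C → rt; then aq. NaHCO3, acidify to pH 3
Reagents that add atoms: none
Why: Acidolysis, in which the tert-butyl ester cleaves by alkyl–oxygen ionisation (the cation leaves as isobutene or is caught by anisole) and the strained acetonide is hydrolysed; ring A, deactivated by its carboxyl group and carrying a twisted methoxy group, should not support benzylic ionisation in the cold, so the (R) centre is kept.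

Compound list
1 | 4-hydroxy-2-methoxybenzaldehyde | COc1cc(O)ccc1C=O | starting material
2 | 2-methoxy-4-{[2-(trimethylsilyl)ethoxy]methoxy}benzaldehyde | COc1cc(OCOCC[Si](C)(C)C)ccc1C=O | intermediate
3 | 2-methylallylboronic acid pinacol ester | CC(=C)CB1OC(C)(C)C(C)(C)O1 | starting material
4 | 2-{[(1R)-1-(2-methoxy-4-{[2-(trimethylsilyl)ethoxy]methoxy}phenyl)-3-methylbut-3-en-1-yl]oxy}-4,4,5,5-tetramethyl-1,3,2-dioxaborolane | COc1cc(OCOCC[Si](C)(C)C)ccc1[C@H](OB2OC(C)(C)C(C)(C)O2)CC(C)=C | intermediate
5 | (1R)-1-(2-methoxy-4-{[2-(trimethylsilyl)ethoxy]methoxy}phenyl)-3-methylbut-3-en-1-ol | COc1cc(OCOCC[Si](C)(C)C)ccc1[C@H](O)CC(C)=C | intermediate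
6 | (1R)-1-(2-methoxy-4-{[2-(trimethylsilyl)ethoxy]methoxy}phenyl)-3-methylbutane-1,3-diol | COc1cc(OCOCC[Si](C)(C)C)ccc1[C@H](O)CC(C)(C)O | intermediate
7 | (4R)-4-(2-methoxy-4-{[2-(trimethylsilyl)ethoxy]methoxy}phenyl)-2,2,6,6-tetramethyl-1,3-dioxane | COc1cc(OCOCC[Si](C)(C)C)ccc1[C@H]2CC(C)(C)OC(C)(C)O2 | intermediate
8 | {2-methoxy-3-[(4R)-2,2,6,6-tetramethyl-1,3-dioxan-4-yl]-6-{[2-(trimethylsilyl)ethoxy]methoxy}phenyl}lithium | COc1c([C@H]2CC(C)(C)OC(C)(C)O2)ccc(OCOCC[Si](C)(C)C)c1[Li] | intermediate
9 | tert-butyl 2-methoxy-3-[(4R)-2,2,6,6-tetramethyl-1,3-dioxan-4-yl]-6-{[2-(trimethylsilyl)ethoxy]methoxy}benzoate | COc1c([C@H]2CC(C)(C)OC(C)(C)O2)ccc(OCOCC[Si](C)(C)C)c1C(=O)OC(C)(C)C | intermediate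
10 | tert-butyl 6-hydroxy-2-methoxy-3-[(4R)-2,2,6,6-tetramethyl-1,3-dioxan-4-yl]benzoate | COc1c([C@H]2CC(C)(C)OC(C)(C)O2)ccc(O)c1C(=O)OC(C)(C)C | intermediate
11 | 3-methylglutaric anhydride (4-methyloxane-2,6-dione) | CC1CC(=O)OC(=O)C1 | starting material
12 | 5-methoxy-3-methyl-5-oxopentanoic acid (racemic) | COC(=O)CC(C)CC(=O)O | intermediate
13 | methyl 5-chloro-3-methyl-5-oxopentanoate (racemic) | COC(=O)CC(C)CC(=O)Cl | intermediate
14 | methyl 6-diazo-3-methyl-5-oxohexanoate (racemic) | COC(=O)CC(C)CC(=O)C=[N+]=[N-] | intermediate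
15 | methyl 6-chloro-3-methyl-5-oxohexanoate (racemic) | COC(=O)CC(C)CC(=O)CCl | intermediate
16 | tert-butyl 2-methoxy-6-[(6-methoxy-4-methyl-2,6-dioxohexyl)oxy]-3-[(4R)-2,2,6,6-tetramethyl-1,3-dioxan-4-yl]benzoate (both epimers at the chain methine) | COc1c([C@H]2CC(C)(C)OC(C)(C)O2)ccc(OCC(=O)CC(C)CC(=O)OC)c1C(=O)OC(C)(C)C | intermediate
17 | tert-butyl 2-methoxy-6-[(4-methyl-2,6-dioxocyclohexyl)oxy]-3-[(4R)-2,2,6,6-tetramethyl-1,3-dioxan-4-yl]benzoate (epimer mixture) | COc1c([C@H]2CC(C)(C)OC(C)(C)O2)ccc(OC2C(=O)CC(C)CC2=O)c1C(=O)OC(C)(C)C | intermediate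
18 | tert-butyl 2-methoxy-6-({4-methyl-6-oxo-2-[(trifluoromethanesulfonyl)oxy]cyclohex-1-en-1-yl}oxy)-3-[(4R)-2,2,6,6-tetramethyl-1,3-dioxan-4-yl]benzoate (epimer mixture) | COc1c([C@H]2CC(C)(C)OC(C)(C)O2)ccc(OC2=C(OS(=O)(=O)C(F)(F)F)CC(C)CC2=O)c1C(=O)OC(C)(C)C | intermediate
19 | tert-butyl 2-methoxy-6-{[2-(methoxycarbonyl)-4-methyl-6-oxocyclohex-1-en-1-yl]oxy}-3-[(4R)-2,2,6,6-tetramethyl-1,3-dioxan-4-yl]benzoate (epimer mixture) | COc1c([C@H]2CC(C)(C)OC(C)(C)O2)ccc(OC2=C(C(=O)OC)CC(C)CC2=O)c1C(=O)OC(C)(C)C | intermediate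
20 | tert-butyl 6-{[5-(N-tert-butyl-S-phenylsulfinimidoyl)-2-(methoxycarbonyl)-4-methyl-6-oxocyclohex-1-en-1-yl]oxy}-2-methoxy-3-[(4R)-2,2,6,6-tetramethyl-1,3-dioxan-4-yl]benzoate (isomer mixture) | COc1c([C@H]2CC(C)(C)OC(C)(C)O2)ccc(OC2=C(C(=O)OC)CC(C)C(S(=NC(C)(C)C)c3ccccc3)C2=O)c1C(=O)OC(C)(C)C | intermediate
21 | tert-butyl 2-methoxy-6-{[2-(methoxycarbonyl)-4-methyl-6-oxocyclohexa-1,4-dien-1-yl]oxy}-3-[(4R)-2,2,6,6-tetramethyl-1,3-dioxan-4-yl]benzoate | COc1c([C@H]2CC(C)(C)OC(C)(C)O2)ccc(OC2=C(C(=O)OC)CC(C)=CC2=O)c1C(=O)OC(C)(C)C | intermediate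
22 | tert-butyl 6-[2-hydroxy-6-(methoxycarbonyl)-4-methylphenoxy]-2-methoxy-3-[(4R)-2,2,6,6-tetramethyl-1,3-dioxan-4-yl]benzoate | COc1c([C@H]2CC(C)(C)OC(C)(C)O2)ccc(Oc2c(O)cc(C)cc2C(=O)OC)c1C(=O)OC(C)(C)C | intermediate
23 | tert-butyl 6-[2-hydroxy-6-(hydroxymethyl)-4-methylphenoxy]-2-methoxy-3-[(4R)-2,2,6,6-tetramethyl-1,3-dioxan-4-yl]benzoate | COc1c([C@H]2CC(C)(C)OC(C)(C)O2)ccc(Oc2c(O)cc(C)cc2CO)c1C(=O)OC(C)(C)C | intermediate
24 | 3-[(1R)-1,3-dihydroxy-3-methylbutyl]-6-[2-hydroxy-6-(hydroxymethyl)-4-methylphenoxy]-2-methoxybenzoic acid | COc1c([C@H](O)CC(C)(C)O)ccc(Oc2c(O)cc(C)cc2CO)c1C(=O)O | target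

Total step count: 15. Longest linear sequence: 13 steps (steps 1–6 and 9–15, from 4-hydroxy-2-methoxybenzaldehyde); steps 7 and 8 form the short side branch.

Steps most likely to fail

Step 10 (ring closure). Intermolecular Claisen or aldol condensation of the keto ester may outrun the ring closure, or the enolate may slowly attack the ring A ester in spite of its shielding. The fallback sets out from phenol 10 and makes the C1'–O bond on a preformed carbocycle. Commercial 5-methylcyclohexane-1,3-dione would be converted by Regitz diazo transfer (4-acetamidobenzenesulfonyl azide, Et3N, MeCN) into 2-diazo-5-methylcyclohexane-1,3-dione F1. The rhodium carbenoid generated from it with Rh2(OAc)4 (dirhodium tetraacetate, 1 mol%) in CH2Cl2 at reflux should insert into the O–H bond of 10 and give dione 17, where the route is rejoined.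

Step 13 (aromatisation). The amide base or the sulfur electrophile may add to the doubly activated ring alkene, or the phenoxide product may react further with excess sulfinimidoyl chloride. The fallback sets out from enone ester 19 and is a Saegusa–Ito oxidation. LiN(SiMe3)2 in the presence of Me3SiCl at −78 °C would give the trimethylsilyl dienol ether F2. With Pd(OAc)2 in MeCN at room temperature this should form a palladium enolate, undergo β-hydride elimination to dienone 21 and tautomerise to phenol 22, where the route is rejoined.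

Step 15 (global deprotection). Under the acid needed for the tert-butyl ester, the tert-butyl cation may alkylate the electron-rich phenol ring B, or the ring B hydroxymethyl group may ionise and be captured. The fallback reverses the last two operations and sets out from 22, in which ring B is still deactivated by its ester and has no benzylic alcohol. The same acid treatment (TFA/CH2Cl2/H2O, 0 °C) would give 3-[(1R)-1,3-dihydroxy-3-methylbutyl]-6-[2-hydroxy-6-(methoxycarbonyl)-4-methylphenoxy]-2-methoxybenzoic acid F3. Excess LiBH4 in THF, which reduces esters but not lithium carboxylates, would then reduce the methyl ester and give target 24.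

Further compounds
F1 | step 10 | 2-diazo-5-methylcyclohexane-1,3-dione | CC1CC(=O)C(=[N+]=[N-])C(=O)C1
F2 | step 13 | tert-butyl 2-methoxy-6-({2-(methoxycarbonyl)-4-methyl-6-[(trimethylsilyl)oxy]cyclohexa-1,5-dien-1-yl}oxy)-3-[(4R)-2,2,6,6-tetramethyl-1,3-dioxan-4-yl]benzoate | COc1c([C@H]2CC(C)(C)OC(C)(C)O2)ccc(OC2=C(C(=O)OC)CC(C)C=C2O[Si](C)(C)C)c1C(=O)OC(C)(C)C
F3 | step 15 | 3-[(1R)-1,3-dihydroxy-3-methylbutyl]-6-[2-hydroxy-6-(methoxycarbonyl)-4-methylphenoxy]-2-methoxybenzoic acid | COc1c([C@H](O)CC(C)(C)O)ccc(Oc2c(O)cc(C)cc2C(=O)OC)c1C(=O)O
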